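**Plan**

1. Retrosynthesis: the six phenols are masked as benzyl ethers (cut last). The side-chain carbinol C3 is taken back to a ketone. The C4–C5 bond of the pentanoate (the CH2–CH2 bond between the carbinol carbon and the side-chain catechol ring) is cut to an acetoacetate γ-carbanion and a benzylic bromide. The ester O–C1 bond is cut to the flavan-3-ol and acetylketene.
2. Forward: no ring is built. The chroman with its A and B rings comes from (+)-catechin, and the side-chain catechol ring from 3,4-bis(benzyloxy)benzyl alcohol. The chain is assembled by O-acetoacetylation at chroman C3–OH, then γ-benzylation (C4–C5), then ketone reduction, then global debenzylation.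
3. Enabling feature: ester carbonyl C1 and carbinol C3 of the acyl chain are 1,3-related, so C1–C4 is a masked acetoacetate whose terminal methyl carbon (C4) becomes the most nucleophilic site as the dianion. C5 is a benzylic carbon on a 3,4-dioxygenated benzene ring and therefore a very good SN2 electrophile.
4. Stereochemistry: C2 (R) and C3 (S) of the chroman ring come from (+)-catechin (chiral pool) and are never touched. Side-chain C3 (S) is set by catalyst control in an (S)-BINAP–Ru hydrogenation of the β-keto ester.

Key step: step 4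

Assumption (remark on the chemistry): the SMILES given specifies a 2R,3S (2,3-trans) flavan-3-ol and a 3S side-chain carbinol. The 2R,3S core has the configuration of commercial (+)-catechin, and the route is built for exactly these descriptors.

**Route**

Step 1
Reactants: 1 (+)-catechin
Product: 2 5,7,3′,4′-tetra-O-benzyl-(+)-catechin
Conditions: BnBr (4.2 equiv), K2CO3 (4.5 equiv), DMF, 0 °C → rt, Ar
Reagents that add atoms: benzyl bromide, BrCc1ccccc1
Why: Williamson ether synthesis in which carbonate ionises only the four phenols and not the C3 secondary alcohol, so benzylation should stop at the tetraether, while low temperature under argon limits C-benzylation of the phloroglucinol ring and epimerisation at C2; no stereocentre is formed.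

Step 2
Reactants: 2 5,7,3′,4′-tetra-O-benzyl-(+)-catechin; 3 2,2,6-trimethyl-4H-1,3-dioxin-4-one
Product: 5 tetra-O-benzylcatechin 3-O-acetoacetate, via acetylketene 4 (not isolated)
Conditions: 3 (1.5 equiv), xylenes, 140 °C, acetone distilled off
Reagents that add atoms: none
Why: Clemens acetoacetylation, in which thermal retro-hetero-Diels–Alder cleavage of 3 releases acetylketene 4 that is captured by the hindered C3 hydroxyl under neutral conditions without a coupling agent; the C3–O bond is not broken, so the 3S configuration is retained.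

Step 3
Reactants: 6 3,4-bis(benzyloxy)benzyl alcohol
Product: 7 3,4-bis(benzyloxy)benzyl bromide
Conditions: PBr3 (0.4 equiv), Et2O, 0 °C; used at once
Reagents that add atoms: phosphorus tribromide, BrP(Br)Br
Why: Standard conversion of a primary benzylic alcohol into the bromide (SN2 by bromide on the phosphite ester), fast at 0 °C for an electron-rich benzylic centre and harmless to aryl benzyl ethers.

Step 4
Reactants: 5 tetra-O-benzylcatechin 3-O-acetoacetate; 7 3,4-bis(benzyloxy)benzyl bromide
Product: 10 tetra-O-benzylcatechin 3-O-{5-[3,4-bis(benzyloxy)phenyl]-3-oxopentanoate}, via dilithium dienolate 8 (not isolated), via lithium enolate 9 (not isolated)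
Conditions: LDA (commercial solution, 2.1 equiv), THF, −78 → 0 °C; then 7 (1.0 equiv), −78 → 0 °C; AcOH quench
Reagents that add atoms: none
Why: Two equivalents of LDA remove first the proton between the two carbonyls and then one from the terminal methyl group, giving dienolate 8, whose terminal (γ) carbanion is the least delocalised and most nucleophilic site and displaces bromide from the benzylic carbon of 7 by SN2, forming the C4–C5 bond and leaving the mono-enolate 9 until the quench. The closest known reaction type is the Huckin–Weiler γ-alkylation of acetoacetate dianions with benzylic and allylic halides. No ring is closed and no stereocentre is created, and chroman C2 and C3 take no part because the two acidic sites of the acetoacetate consume the base. The selectivity needed is γ-C- over α-C- and O-alkylation and mono- over dialkylation; it is secured by the dianion itself, since the α-carbon stays masked as the stabilised enolate and product 9 is far less nucleophilic than 8, and by the soft, highly SN2-reactive benzylic bromide used in no excess. The enolate charge and the bulk of the secondary flavanyl ester should suppress Claisen-type attack at the ester carbonyl.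

Step 5
Reactants: 10 tetra-O-benzylcatechin 3-O-{5-[3,4-bis(benzyloxy)phenyl]-3-oxopentanoate}
Product: 11 tetra-O-benzylcatechin 3-O-{(3S)-5-[3,4-bis(benzyloxy)phenyl]-3-hydroxypentanoate}
Conditions: H2 (10 atm), RuCl2[(S)-BINAP](dmf)n (2 mol %), CH2Cl2/MeOH 3:1, 45 °C
Reagents that add atoms: none
Why: Noyori asymmetric hydrogenation of a β-keto ester, in which the substrate chelates Ru(II) through the ketone and ester carbonyls and hydride is delivered to the face fixed by (S)-BINAP, which in the 3-oxoalkanoate series should give the (3S)-hydroxy ester under catalyst control, the aryl benzyl ethers being inert to the homogeneous Ru catalyst.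

Step 6
Reactants: 11 tetra-O-benzylcatechin 3-O-{(3S)-5-[3,4-bis(benzyloxy)phenyl]-3-hydroxypentanoate}
Product: 12 phylloflavan
Conditions: H2 (1 atm), 20% Pd(OH)2/C, THF/MeOH 1:1, rt; filtration and concentration under Ar
Reagents that add atoms: none
Why: Heterogeneous hydrogenolysis of the six aryl benzyl ethers over Pearlman's catalyst, the usual last step for 3-O-acylated flavan-3-ols, which at 1 atm and room temperature should leave the ester, the secondary alcohol, the cyclic benzylic C2–O1 ether and all three stereocentres untouched.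

**Compound list**

1 | (+)-catechin, (2R,3S)-2-(3,4-dihydroxyphenyl)chromane-3,5,7-triol | O[C@H]1Cc2c(O)cc(O)cc2O[C@@H]1c1ccc(O)c(O)c1 | starting material
2 | 5,7,3′,4′-tetra-O-benzyl-(+)-catechin, (2R,3S)-5,7-bis(benzyloxy)-2-[3,4-bis(benzyloxy)phenyl]chroman-3-ol | O[C@H]1Cc2c(OCc3ccccc3)cc(OCc3ccccc3)cc2O[C@@H]1c1ccc(OCc2ccccc2)c(OCc2ccccc2)c1 | intermediate
3 | 2,2,6-trimethyl-4H-1,3-dioxin-4-one (diketene–acetone adduct) | CC1=CC(=O)OC(C)(C)O1 | starting material
4 | acetylketene | CC(=O)C=C=O | intermediate
5 | tetra-O-benzylcatechin 3-O-acetoacetate, (2R,3S)-5,7-bis(benzyloxy)-2-[3,4-bis(benzyloxy)phenyl]chroman-3-yl 3-oxobutanoate | CC(=O)CC(=O)O[C@H]1Cc2c(OCc3ccccc3)cc(OCc3ccccc3)cc2O[C@@H]1c1ccc(OCc2ccccc2)c(OCc2ccccc2)c1 | intermediate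
6 | 3,4-bis(benzyloxy)benzyl alcohol | OCc1ccc(OCc2ccccc2)c(OCc2ccccc2)c1 | starting material
7 | 3,4-bis(benzyloxy)benzyl bromide | BrCc1ccc(OCc2ccccc2)c(OCc2ccccc2)c1 | intermediate
8 | dilithium dienolate (1,3-dianion) of acetoacetate 5 | [Li+].[Li+].C=C([O-])C=C([O-])O[C@H]1Cc2c(OCc3ccccc3)cc(OCc3ccccc3)cc2O[C@@H]1c1ccc(OCc2ccccc2)c(OCc2ccccc2)c1 | intermediate
9 | lithium enolate of keto ester 10 | [Li+].[O-]C(CCc1ccc(OCc2ccccc2)c(OCc2ccccc2)c1)=CC(=O)O[C@H]1Cc2c(OCc3ccccc3)cc(OCc3ccccc3)cc2O[C@@H]1c1ccc(OCc2ccccc2)c(OCc2ccccc2)c1 | intermediate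
10 | tetra-O-benzylcatechin 3-O-{5-[3,4-bis(benzyloxy)phenyl]-3-oxopentanoate} | O=C(CC(=O)CCc1ccc(OCc2ccccc2)c(OCc2ccccc2)c1)O[C@H]1Cc2c(OCc3ccccc3)cc(OCc3ccccc3)cc2O[C@@H]1c1ccc(OCc2ccccc2)c(OCc2ccccc2)c1 | intermediate
11 | tetra-O-benzylcatechin 3-O-{(3S)-5-[3,4-bis(benzyloxy)phenyl]-3-hydroxypentanoate} (hexa-O-benzylphylloflavan) | O=C(C[C@@H](O)CCc1ccc(OCc2ccccc2)c(OCc2ccccc2)c1)O[C@H]1Cc2c(OCc3ccccc3)cc(OCc3ccccc3)cc2O[C@@H]1c1ccc(OCc2ccccc2)c(OCc2ccccc2)c1 | intermediate
12 | phylloflavan, (2R,3S)-2-(3,4-dihydroxyphenyl)-5,7-dihydroxychroman-3-yl (3S)-5-(3,4-dihydroxyphenyl)-3-hydroxypentanoate | O=C(C[C@@H](O)CCc1ccc(O)c(O)c1)O[C@H]1Cc2c(O)cc(O)cc2O[C@@H]1c1ccc(O)c(O)c1 | target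

**Count**

Total steps: 6. Longest linear sequence: 5 (steps 1, 2, 4, 5, 6 from (+)-catechin).

**Steps most likely to fail**

Step 4. What may go wrong: incomplete second deprotonation followed by proton transfer between dianion and product, alkylation at the α-carbon or at oxygen, double benzylation, or base-induced loss of the flavan-3-olate from the ester. The fallback sets out from 3 and 7 and comes back to the route at 10. It forms the C4–C5 bond on the small achiral dioxinone before the flavan is attached. The lithium dienolate of 3 (LDA, THF/DMPU, −78 °C) would be alkylated at the 6-methyl carbon by 7 to give 6-{2-[3,4-bis(benzyloxy)phenyl]ethyl}-2,2-dimethyl-4H-1,3-dioxin-4-one F1. Heating F1 with alcohol 2 in toluene at 110 °C would release the acylketene 5-[3,4-bis(benzyloxy)phenyl]-3-oxopent-1-en-1-one F2, which is trapped by the C3 hydroxyl of 2 to give 10.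

Step 5. What may go wrong: slow turnover with the bulky, poorly soluble hexabenzyl substrate, alcoholysis of the activated β-keto ester by the protic cosolvent, and erosion of facial selectivity if harsher conditions are then needed. The fallback sets out from 7 and comes back at 11. It sets the stereocentre on a simple methyl ester and esterifies afterwards. The dianion of methyl acetoacetate (LDA, 2 equiv, THF) would be alkylated with 7 to give methyl 5-[3,4-bis(benzyloxy)phenyl]-3-oxopentanoate F3. Hydrogenation with the same (S)-BINAP–Ru catalyst in MeOH should give methyl (3S)-5-[3,4-bis(benzyloxy)phenyl]-3-hydroxypentanoate F4. Silylation (TBSCl, imidazole, DMF) gives the silyl ether methyl (3S)-5-[3,4-bis(benzyloxy)phenyl]-3-(tert-butyldimethylsilyloxy)pentanoate F5, and saponification (LiOH, THF/H2O) gives (3S)-5-[3,4-bis(benzyloxy)phenyl]-3-(tert-butyldimethylsilyloxy)pentanoic acid F6. Steglich esterification of F6 with 2 (DCC, DMAP, CH2Cl2) gives the 3-O-silyl ether of 11, F7, and HF·pyridine in THF removes the silyl group to give 11.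

Step 1. What may go wrong: competing C-benzylation of the ambident phloroglucinol phenoxide, over-alkylation at the C3 hydroxyl, and base-induced epimerisation at C2. The fallback sets out from 1 and comes back at 2. Peracetylation (Ac2O, pyridine) gives penta-O-acetyl-(+)-catechin F8. Treatment with NaH, BnCl and a measured amount of water in DMF (0 °C → rt) generates hydroxide slowly, so each aryl acetate is cleaved and the phenoxide benzylated at low standing concentration; this should give 3-O-acetyl-5,7,3′,4′-tetra-O-benzyl-(+)-catechin F9. Methanolysis of the remaining alkyl acetate (K2CO3, MeOH/THF) gives 2.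

**Further compounds**

F1 | step 4 | 6-{2-[3,4-bis(benzyloxy)phenyl]ethyl}-2,2-dimethyl-4H-1,3-dioxin-4-one | CC1(C)OC(=O)C=C(CCc2ccc(OCc3ccccc3)c(OCc3ccccc3)c2)O1
F2 | step 4 | 5-[3,4-bis(benzyloxy)phenyl]-3-oxopent-1-en-1-one (acylketene) | O=C=CC(=O)CCc1ccc(OCc2ccccc2)c(OCc2ccccc2)c1
F3 | step 5 | methyl 5-[3,4-bis(benzyloxy)phenyl]-3-oxopentanoate | COC(=O)CC(=O)CCc1ccc(OCc2ccccc2)c(OCc2ccccc2)c1
F4 | step 5 | methyl (3S)-5-[3,4-bis(benzyloxy)phenyl]-3-hydroxypentanoate | COC(=O)C[C@@H](O)CCc1ccc(OCc2ccccc2)c(OCc2ccccc2)c1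
F5 | step 5 | methyl (3S)-5-[3,4-bis(benzyloxy)phenyl]-3-(tert-butyldimethylsilyloxy)pentanoate | COC(=O)C[C@@H](O[Si](C)(C)C(C)(C)C)CCc1ccc(OCc2ccccc2)c(OCc2ccccc2)c1
F6 | step 5 | (3S)-5-[3,4-bis(benzyloxy)phenyl]-3-(tert-butyldimethylsilyloxy)pentanoic acid | OC(=O)C[C@@H](O[Si](C)(C)C(C)(C)C)CCc1ccc(OCc2ccccc2)c(OCc2ccccc2)c1
F7 | step 5 | tetra-O-benzylcatechin 3-O-{(3S)-5-[3,4-bis(benzyloxy)phenyl]-3-(tert-butyldimethylsilyloxy)pentanoate} | O=C(C[C@@H](O[Si](C)(C)C(C)(C)C)CCc1ccc(OCc2ccccc2)c(OCc2ccccc2)c1)O[C@H]1Cc2c(OCc3ccccc3)cc(OCc3ccccc3)cc2O[C@@H]1c1ccc(OCc2ccccc2)c(OCc2ccccc2)c1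
F8 | step 1 | penta-O-acetyl-(+)-catechin | CC(=O)O[C@H]1Cc2c(OC(C)=O)cc(OC(C)=O)cc2O[C@@H]1c1ccc(OC(C)=O)c(OC(C)=O)c1
F9 | step 1 | 3-O-acetyl-5,7,3′,4′-tetra-O-benzyl-(+)-catechin | CC(=O)O[C@H]1Cc2c(OCc3ccccc3)cc(OCc3ccccc3)cc2O[C@@H]1c1ccc(OCc2ccccc2)c(OCc2ccccc2)c1
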